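**Plan**
- Cuts: flavone ring C at O1–C2, C3–C4 and C4–C4a (ortho-iodophenol + CO + catechol alkyne); then the cyclohexane bond C-a–C-f; then C-b–C-c (Ireland–Claisen) and the ester C–O bond.
- Feature: with the cyclohexane labelled C-a (C=CH2), C-b (CH carrying CH2Ar), C-c (CMe2), C-d and C-e (CH2) and C-f (CHOH), the neighbours C-a/C-f form an allylic alcohol on a 1,1-disubstituted alkene. This is what a terminal alkyne on C-b and an aldehyde at C-f give on reductive coupling.
- Forward: protected phloroglucinaldehyde → 3-arylpropanoic acid → ester of a chiral allylic alcohol → Ireland–Claisen (C-b–C-c, chain complete) → ynal → nickel-catalysed closure of the cyclohexane → ring C by carbonylative annulation on ring A → fluoride deprotection.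
- Stereochemistry: C-b from (S)-but-3-ene-1,2-diol by 1,3-chirality transfer through the chair transition state of the Ireland–Claisen rearrangement; C-f from the chiral carbene ligand on nickel in the ring closure.

Key step: step 14

Abbreviations: SEM = 2-(trimethylsilyl)ethoxymethyl, TIPS = triisopropylsilyl, TBS = tert-butyldimethylsilyl; Ar = 2,6-bis(SEM-oxy)-4-(TIPS-oxy)phenyl.
Remark (assumption): the (R,R)-enantiomer of the C2-symmetric carbene ligand is taken as the one that directs C-a to the Re face of the aldehyde in 21; if the sense is opposite, the (S,S)-ligand is used with no other change.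

Step 1
Reactants: 1 (S)-but-3-ene-1,2-diol
Product: 2 (S)-1-(TBS-oxy)but-3-en-2-ol
Conditions: TBSCl (1.05 equiv), imidazole, CH2Cl2, −20 → 0 °C
Reagents that add atoms: tert-butyldimethylsilyl chloride, CC(C)(C)[Si](C)(C)Cl
Why: Silyl ether formation with a bulky chlorosilane is selective for the primary hydroxyl of a 1,2-diol and leaves the carbinol stereocentre untouched.

Step 2
Reactants: 2 (S)-1-(TBS-oxy)but-3-en-2-ol; 3 2-methylbut-2-ene
Product: 4 (S)-1-(TBS-oxy)-4-methylpent-3-en-2-ol
Conditions: second-generation Grubbs catalyst (3 mol %), neat 3 (excess), 40 °C, sealed tube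
Reagents that add atoms: none
Why: Olefin cross-metathesis of a terminal alkene with excess 2-methylbut-2-ene exchanges the methylidene terminus for an isopropylidene group while propene escapes, and the allylic stereocentre is not involved.

Step 3
Reactants: 5 2,4,6-trihydroxybenzaldehyde
Product: 6 2,6-dihydroxy-4-(TIPS-oxy)benzaldehyde
Conditions: TIPSCl (1.05 equiv), imidazole, DMF, 0 °C
Reagents that add atoms: triisopropylsilyl chloride, CC(C)[Si](Cl)(C(C)C)C(C)C
Why: Regioselective phenol silylation, because the 4-hydroxyl is the most acidic and the only one not hydrogen-bonded to the formyl group.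

Step 4
Reactants: 6 2,6-dihydroxy-4-(TIPS-oxy)benzaldehyde
Product: 7 2,6-bis(SEM-oxy)-4-(TIPS-oxy)benzaldehyde
Conditions: NaH (2.3 equiv), SEMCl (2.5 equiv), THF–DMF, 0 °C → rt
Reagents that add atoms: 2-(trimethylsilyl)ethoxymethyl chloride, C[Si](C)(C)CCOCCl
Why: Williamson-type O-alkylation, in which double deprotonation breaks the hydrogen bonds to the formyl group and both phenoxides are captured by the reactive chloromethyl ether, while the hindered aryl TIPS ether resists the non-nucleophilic base.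

Step 5
Reactants: 7 2,6-bis(SEM-oxy)-4-(TIPS-oxy)benzaldehyde; 8 Meldrum's acid
Product: 10 5-(Ar-methyl)-2,2-dimethyl-1,3-dioxane-4,6-dione, via arylidene Meldrum's acid 9 (not isolated)
Conditions: L-proline (20 mol %), Hantzsch ester (1.1 equiv), EtOH, rt
Reagents that add atoms: none
Why: Three-component reductive alkylation, in which amine-catalysed Knoevenagel condensation gives the electron-poor arylidene 9 and hydride transfer from the Hantzsch ester reduces it in the same flask under conditions mild enough for the SEM and TIPS ethers.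

Step 6
Reactants: 10 5-(Ar-methyl)-2,2-dimethyl-1,3-dioxane-4,6-dione
Product: 12 3-Ar-propanoic acid, via arylmethylmalonic acid 11 (not isolated)
Conditions: pyridine–H2O (10:1), 100 °C
Reagents that add atoms: water, O
Why: Hydrolytic opening of the dioxanedione followed by thermal decarboxylation of the malonic acid in hot aqueous pyridine, a basic medium that spares the acid-labile SEM acetals.

Step 7
Reactants: 12 3-Ar-propanoic acid; 4 (S)-1-(TBS-oxy)-4-methylpent-3-en-2-ol
Product: 13 (S)-1-(TBS-oxy)-4-methylpent-3-en-2-yl 3-Ar-propanoate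
Conditions: DCC (1.2 equiv), DMAP (10 mol %), CH2Cl2, 0 °C → rt
Reagents that add atoms: none
Why: Steglich esterification acylates the secondary allylic alcohol at oxygen without touching its C–O bond, so the configuration of 4 is carried into the ester unchanged.

Step 8
Reactants: 13 (S)-1-(TBS-oxy)-4-methylpent-3-en-2-yl 3-Ar-propanoate
Product: 16 (2S,4E)-2-(Ar-methyl)-6-(TBS-oxy)-3,3-dimethylhex-4-en-1-ol, via silyl ketene acetal 14 (not isolated), via trimethylsilyl ester 15 (not isolated)
Conditions: LiN(iPr)2 (1.3 equiv), THF, −78 °C; Me3SiCl–Et3N, −78 °C → 60 °C; then LiAlH4, 0 °C → rt; aq. KNaC4H4O6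
Reagents that add atoms: none
Why: Ireland–Claisen rearrangement, in which kinetic enolisation in THF without polar additive gives the ketene acetal 14 with ArCH2 cis to the allyloxy oxygen, the chair transition state places the CH2OTBS group of the (S)-carbinol equatorial (the axial alternative clashes with the axial methyl of the isopropylidene terminus) so that the C–O stereocentre is exchanged for (S)-configured C-b and an E alkene, and LiAlH4 then reduces the silyl ester 15 to the primary alcohol in the same flask.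

Step 9
Reactants: 16 (2S,4E)-2-(Ar-methyl)-6-(TBS-oxy)-3,3-dimethylhex-4-en-1-ol
Product: 17 (S)-2-(Ar-methyl)-6-(TBS-oxy)-3,3-dimethylhexan-1-ol
Conditions: H2 (1 atm), PtO2 (5 mol %), EtOAc, rt
Reagents that add atoms: none
Why: Heterogeneous catalytic hydrogenation saturates the only C=C bond, platinum being chosen because it causes less hydrogenolysis of the allylic silyl ether than palladium, and C-b is not affected.

Step 10
Reactants: 17 (S)-2-(Ar-methyl)-6-(TBS-oxy)-3,3-dimethylhexan-1-ol
Product: 18 (S)-2-(Ar-methyl)-6-(TBS-oxy)-3,3-dimethylhexanal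
Conditions: Dess–Martin periodinane (1.3 equiv), pyridine, CH2Cl2, 0 °C → rt
Reagents that add atoms: none
Why: Dess–Martin oxidation of the primary alcohol under buffered conditions stops at the aldehyde and does not epimerise the α-stereocentre C-b.

Step 11
Reactants: 18 (S)-2-(Ar-methyl)-6-(TBS-oxy)-3,3-dimethylhexanal
Product: 19 (5S)-5-(Ar-methyl)-1-(TBS-oxy)-4,4-dimethylhept-6-yne
Conditions: dimethyl (1-diazo-2-oxopropyl)phosphonate (1.5 equiv), K2CO3 (2 equiv), MeOH, 0 °C → rt
Reagents that add atoms: dimethyl (1-diazo-2-oxopropyl)phosphonate, COP(=O)(OC)C(=[N+]=[N-])C(C)=O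
Why: Ohira–Bestmann homologation, in which the diazophosphonate anion released by methanolysis adds to the aldehyde and the resulting alkylidene carbene undergoes 1,2-hydride shift to the terminal alkyne, while C-b, flanked by a quaternary carbon, enolises slowly and should keep its configuration.

Step 12
Reactants: 19 (5S)-5-(Ar-methyl)-1-(TBS-oxy)-4,4-dimethylhept-6-yne
Product: 20 (5S)-5-(Ar-methyl)-4,4-dimethylhept-6-yn-1-ol
Conditions: camphorsulfonic acid (10 mol %), MeOH–CH2Cl2 (1:1), 0 °C
Reagents that add atoms: none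
Why: Acid-catalysed methanolysis is selective for the primary alkyl TBS ether, since aryl silyl ethers are cleaved by nucleophiles and not by dilute acid, and the aryl SEM acetals survive brief exposure to catalytic sulfonic acid at 0 °C.

Step 13
Reactants: 20 (5S)-5-(Ar-methyl)-4,4-dimethylhept-6-yn-1-ol
Product: 21 (5S)-5-(Ar-methyl)-4,4-dimethylhept-6-ynal
Conditions: Dess–Martin periodinane (1.3 equiv), pyridine, CH2Cl2, 0 °C → rt
Reagents that add atoms: none
Why: Dess–Martin oxidation converts the primary alcohol into the aldehyde in the presence of the terminal alkyne and completes the ynal.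

Step 14
Reactants: 21 (5S)-5-(Ar-methyl)-4,4-dimethylhept-6-ynal; 22 triethylsilane
Product: 23 triethyl{[(1S,3S)-3-(Ar-methyl)-4,4-dimethyl-2-methylidenecyclohexyl]oxy}silane
Conditions: Ni(cod)2 (10 mol %), (R,R)-1,3-diaryl-4,5-diphenylimidazolinium tetrafluoroborate (10 mol %, aryl = ortho,ortho'-disubstituted phenyl), KOtBu (10 mol %), 22 (2 equiv), THF, rt, 21 added by syringe pump
Reagents that add atoms: none
Why: Zerovalent nickel carrying the chiral carbene binds the terminal alkyne and the aldehyde of 21 and undergoes oxidative cyclisation to a five-membered oxanickelacycle in which the internal alkyne carbon C-a is bonded to the carbonyl carbon C-f; σ-bond metathesis of the Ni–O bond with the silane and C–H reductive elimination then release the silyl ether and the exocyclic methylene. The closest known reaction type is the nickel-catalysed reductive cyclisation of ynals with trialkylsilanes. The cyclohexane closes in the 6-exo-dig mode, which is the rule for a four-atom tether, and the gem-dimethyl group on C-c favours the folded conformer. The new stereocentre C-f is controlled by the chiral carbene ligand, which must deliver C-a to the Re face of the aldehyde so that the C–O bond ends trans to the arylmethyl group on C-b. The substrate itself should exert only a weak bias, because an equatorial arylmethyl group (leading to cis) has two gauche contacts to the gem-dimethyl pair plus allylic strain while an axial one (leading to trans) has two syn-axial hydrogens, so ligand control should prevail, and any (R)-configured 21 leaking from step 8 is turned into the cis diastereomer, which chromatography removes. Cyclisation must also outrun oligomerisation of the terminal alkyne, which slow addition of 21 at high dilution secures.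

Step 15
Reactants: 23 triethyl{[(1S,3S)-3-(Ar-methyl)-4,4-dimethyl-2-methylidenecyclohexyl]oxy}silane
Product: 24 (1S,3S)-3-{[4-hydroxy-2,6-bis(SEM-oxy)phenyl]methyl}-4,4-dimethyl-2-methylidenecyclohexan-1-ol
Conditions: Bu4NF (2.5 equiv), THF, 0 °C → rt; aq. NH4Cl
Reagents that add atoms: none
Why: Fluoride-induced desilylation removes the aryl TIPS and the alkyl triethylsilyl ethers at or below room temperature, whereas SEM ethers on an electron-rich ring need heating with fluoride and stay on, so only the phenol para to the benzylic carbon is unmasked.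

Step 16
Reactants: 24 (1S,3S)-3-{[4-hydroxy-2,6-bis(SEM-oxy)phenyl]methyl}-4,4-dimethyl-2-methylidenecyclohexan-1-ol
Product: 25 (1S,3S)-3-{[4-hydroxy-3-iodo-2,6-bis(SEM-oxy)phenyl]methyl}-4,4-dimethyl-2-methylidenecyclohexan-1-ol
Conditions: N-iodosuccinimide (1.0 equiv), CH2Cl2, −40 → 0 °C, dark
Reagents that add atoms: N-iodosuccinimide, O=C1CCC(=O)N1I
Why: Electrophilic aromatic iodination of the strongly activated phenol takes place ortho to the free hydroxyl (the two open ring positions are constitutionally equivalent) much faster than any reaction of the 1,1-disubstituted alkene, so one equivalent at low temperature should give the mono-iodide.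

Step 17
Reactants: 26 3,4-dihydroxybenzaldehyde
Product: 27 3,4-bis(TBS-oxy)benzaldehyde
Conditions: TBSCl (2.4 equiv), imidazole, DMF, rt
Reagents that add atoms: tert-butyldimethylsilyl chloride, CC(C)(C)[Si](C)(C)Cl
Why: Standard silyl ether formation on both catechol hydroxyls gives a protecting group that falls to fluoride in the last step.

Step 18
Reactants: 27 3,4-bis(TBS-oxy)benzaldehyde
Product: 28 4-ethynyl-1,2-bis(TBS-oxy)benzene
Conditions: Me3SiCHN2 (1.2 equiv), LiN(iPr)2 (1.2 equiv), THF, −78 °C; then 27, −78 °C → rt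
Reagents that add atoms: (trimethylsilyl)diazomethane, C[Si](C)(C)C=[N+]=[N-]
Why: Colvin rearrangement, in which lithiated (trimethylsilyl)diazomethane adds to the aldehyde, Peterson-type elimination gives a diazoalkene and the derived alkylidene carbene rearranges to the arylacetylene, under cold non-protic conditions that spare the base-labile aryl silyl ethers.

Step 19
Reactants: 25 (1S,3S)-3-{[4-hydroxy-3-iodo-2,6-bis(SEM-oxy)phenyl]methyl}-4,4-dimethyl-2-methylidenecyclohexan-1-ol; 28 4-ethynyl-1,2-bis(TBS-oxy)benzene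
Product: 31 2-[3,4-bis(TBS-oxy)phenyl]-6-{[(1S,3S)-3-hydroxy-6,6-dimethyl-2-methylidenecyclohexyl]methyl}-5,7-bis(SEM-oxy)-4H-chromen-4-one, via alkynone 29 (not isolated), via enaminone 30 (not isolated)
Conditions: PdCl2(PPh3)2 (5 mol %), CO (1 atm), Et2NH (10 equiv), DMF, 60 °C
Reagents that add atoms: carbon monoxide, [C-]#[O+]
Why: Palladium-catalysed carbonylative alkynylation (oxidative addition of the aryl iodide to zerovalent palladium, CO insertion, coupling with the alkyne) gives the ortho-hydroxyaryl alkynone 29, diethylamine adds to it to form enaminone 30, and the phenol then displaces the amine in a 6-endo addition–elimination that closes ring C as the flavone and not as the aurone.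

Step 20
Reactants: 31 2-[3,4-bis(TBS-oxy)phenyl]-6-{[(1S,3S)-3-hydroxy-6,6-dimethyl-2-methylidenecyclohexyl]methyl}-5,7-bis(SEM-oxy)-4H-chromen-4-one
Product: 32 target
Conditions: Bu4NF (12 equiv), THF–DMPU (3:1), 50 °C, argon; aq. NH4Cl
Reagents that add atoms: none
Why: Fluoride-mediated global deprotection cleaves the aryl TBS ethers at once and, on warming, fragments the SEM ethers (now attached to phenoxides that the chromone carbonyl makes good leaving groups) to ethene and formaldehyde, under basic conditions that avoid acid-promoted cyclisation of a phenol onto the exocyclic alkene.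

**Compound list**
1 | (S)-but-3-ene-1,2-diol | C=C[C@H](O)CO | starting material
2 | (S)-1-(TBS-oxy)but-3-en-2-ol | C=C[C@H](O)CO[Si](C)(C)C(C)(C)C | intermediate
3 | 2-methylbut-2-ene | CC=C(C)C | starting material
4 | (S)-1-(TBS-oxy)-4-methylpent-3-en-2-ol | CC(C)=C[C@H](O)CO[Si](C)(C)C(C)(C)C | intermediate
5 | 2,4,6-trihydroxybenzaldehyde | O=Cc1c(O)cc(O)cc1O | starting material
6 | 2,6-dihydroxy-4-(TIPS-oxy)benzaldehyde | O=Cc1c(O)cc(O[Si](C(C)C)(C(C)C)C(C)C)cc1O | intermediate
7 | 2,6-bis(SEM-oxy)-4-(TIPS-oxy)benzaldehyde | O=Cc1c(OCOCC[Si](C)(C)C)cc(O[Si](C(C)C)(C(C)C)C(C)C)cc1OCOCC[Si](C)(C)C | intermediate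
8 | Meldrum's acid (2,2-dimethyl-1,3-dioxane-4,6-dione) | CC1(C)OC(=O)CC(=O)O1 | starting material
9 | 5-(Ar-methylidene)-2,2-dimethyl-1,3-dioxane-4,6-dione | CC1(C)OC(=O)C(=Cc2c(OCOCC[Si](C)(C)C)cc(O[Si](C(C)C)(C(C)C)C(C)C)cc2OCOCC[Si](C)(C)C)C(=O)O1 | intermediate (not isolated)
10 | 5-(Ar-methyl)-2,2-dimethyl-1,3-dioxane-4,6-dione | CC1(C)OC(=O)C(Cc2c(OCOCC[Si](C)(C)C)cc(O[Si](C(C)C)(C(C)C)C(C)C)cc2OCOCC[Si](C)(C)C)C(=O)O1 | intermediate
11 | 2-(Ar-methyl)malonic acid | OC(=O)C(Cc1c(OCOCC[Si](C)(C)C)cc(O[Si](C(C)C)(C(C)C)C(C)C)cc1OCOCC[Si](C)(C)C)C(=O)O | intermediate (not isolated)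
12 | 3-Ar-propanoic acid | OC(=O)CCc1c(OCOCC[Si](C)(C)C)cc(O[Si](C(C)C)(C(C)C)C(C)C)cc1OCOCC[Si](C)(C)C | intermediate
13 | (S)-1-(TBS-oxy)-4-methylpent-3-en-2-yl 3-Ar-propanoate | CC(C)=C[C@H](OC(=O)CCc1c(OCOCC[Si](C)(C)C)cc(O[Si](C(C)C)(C(C)C)C(C)C)cc1OCOCC[Si](C)(C)C)CO[Si](C)(C)C(C)(C)C | intermediate
14 | O-trimethylsilyl ketene acetal of 13, ArCH2 cis to the allyloxy oxygen | CC(C)=C[C@H](O/C(O[Si](C)(C)C)=C\Cc1c(OCOCC[Si](C)(C)C)cc(O[Si](C(C)C)(C(C)C)C(C)C)cc1OCOCC[Si](C)(C)C)CO[Si](C)(C)C(C)(C)C | intermediate (not isolated)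
15 | trimethylsilyl (2S,4E)-2-(Ar-methyl)-6-(TBS-oxy)-3,3-dimethylhex-4-enoate | C[Si](C)(C)OC(=O)[C@@H](Cc1c(OCOCC[Si](C)(C)C)cc(O[Si](C(C)C)(C(C)C)C(C)C)cc1OCOCC[Si](C)(C)C)C(C)(C)/C=C/CO[Si](C)(C)C(C)(C)C | intermediate (not isolated)
16 | (2S,4E)-2-(Ar-methyl)-6-(TBS-oxy)-3,3-dimethylhex-4-en-1-ol | OC[C@@H](Cc1c(OCOCC[Si](C)(C)C)cc(O[Si](C(C)C)(C(C)C)C(C)C)cc1OCOCC[Si](C)(C)C)C(C)(C)/C=C/CO[Si](C)(C)C(C)(C)C | intermediate
17 | (S)-2-(Ar-methyl)-6-(TBS-oxy)-3,3-dimethylhexan-1-ol | OC[C@@H](Cc1c(OCOCC[Si](C)(C)C)cc(O[Si](C(C)C)(C(C)C)C(C)C)cc1OCOCC[Si](C)(C)C)C(C)(C)CCCO[Si](C)(C)C(C)(C)C | intermediate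
18 | (S)-2-(Ar-methyl)-6-(TBS-oxy)-3,3-dimethylhexanal | O=C[C@@H](Cc1c(OCOCC[Si](C)(C)C)cc(O[Si](C(C)C)(C(C)C)C(C)C)cc1OCOCC[Si](C)(C)C)C(C)(C)CCCO[Si](C)(C)C(C)(C)C | intermediate
19 | (5S)-5-(Ar-methyl)-1-(TBS-oxy)-4,4-dimethylhept-6-yne | C#C[C@@H](Cc1c(OCOCC[Si](C)(C)C)cc(O[Si](C(C)C)(C(C)C)C(C)C)cc1OCOCC[Si](C)(C)C)C(C)(C)CCCO[Si](C)(C)C(C)(C)C | intermediate
20 | (5S)-5-(Ar-methyl)-4,4-dimethylhept-6-yn-1-ol | C#C[C@@H](Cc1c(OCOCC[Si](C)(C)C)cc(O[Si](C(C)C)(C(C)C)C(C)C)cc1OCOCC[Si](C)(C)C)C(C)(C)CCCO | intermediate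
21 | (5S)-5-(Ar-methyl)-4,4-dimethylhept-6-ynal | C#C[C@@H](Cc1c(OCOCC[Si](C)(C)C)cc(O[Si](C(C)C)(C(C)C)C(C)C)cc1OCOCC[Si](C)(C)C)C(C)(C)CCC=O | intermediate
22 | triethylsilane | CC[SiH](CC)CC | starting material
23 | triethyl{[(1S,3S)-3-(Ar-methyl)-4,4-dimethyl-2-methylidenecyclohexyl]oxy}silane | C=C1[C@@H](Cc2c(OCOCC[Si](C)(C)C)cc(O[Si](C(C)C)(C(C)C)C(C)C)cc2OCOCC[Si](C)(C)C)C(C)(C)CC[C@@H]1O[Si](CC)(CC)CC | intermediate
24 | (1S,3S)-3-{[4-hydroxy-2,6-bis(SEM-oxy)phenyl]methyl}-4,4-dimethyl-2-methylidenecyclohexan-1-ol | C=C1[C@@H](Cc2c(OCOCC[Si](C)(C)C)cc(O)cc2OCOCC[Si](C)(C)C)C(C)(C)CC[C@@H]1O | intermediate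
25 | (1S,3S)-3-{[4-hydroxy-3-iodo-2,6-bis(SEM-oxy)phenyl]methyl}-4,4-dimethyl-2-methylidenecyclohexan-1-ol | C=C1[C@@H](Cc2c(OCOCC[Si](C)(C)C)cc(O)c(I)c2OCOCC[Si](C)(C)C)C(C)(C)CC[C@@H]1O | intermediate
26 | 3,4-dihydroxybenzaldehyde | O=Cc1ccc(O)c(O)c1 | starting material
27 | 3,4-bis(TBS-oxy)benzaldehyde | O=Cc1ccc(O[Si](C)(C)C(C)(C)C)c(O[Si](C)(C)C(C)(C)C)c1 | intermediate
28 | 4-ethynyl-1,2-bis(TBS-oxy)benzene | C#Cc1ccc(O[Si](C)(C)C(C)(C)C)c(O[Si](C)(C)C(C)(C)C)c1 | intermediate
29 | 1-{6-hydroxy-3-{[(1S,3S)-3-hydroxy-6,6-dimethyl-2-methylidenecyclohexyl]methyl}-2,4-bis(SEM-oxy)phenyl}-3-[3,4-bis(TBS-oxy)phenyl]prop-2-yn-1-one | C=C1[C@@H](Cc2c(OCOCC[Si](C)(C)C)cc(O)c(C(=O)C#Cc3ccc(O[Si](C)(C)C(C)(C)C)c(O[Si](C)(C)C(C)(C)C)c3)c2OCOCC[Si](C)(C)C)C(C)(C)CC[C@@H]1O | intermediate (not isolated)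
30 | 3-(diethylamino) enone from 29 and diethylamine (alkene geometry not defined) | C=C1[C@@H](Cc2c(OCOCC[Si](C)(C)C)cc(O)c(C(=O)C=C(N(CC)CC)c3ccc(O[Si](C)(C)C(C)(C)C)c(O[Si](C)(C)C(C)(C)C)c3)c2OCOCC[Si](C)(C)C)C(C)(C)CC[C@@H]1O | intermediate (not isolated)
31 | 2-[3,4-bis(TBS-oxy)phenyl]-6-{[(1S,3S)-3-hydroxy-6,6-dimethyl-2-methylidenecyclohexyl]methyl}-5,7-bis(SEM-oxy)-4H-chromen-4-one | C=C1[C@@H](Cc2c(OCOCC[Si](C)(C)C)cc3oc(-c4ccc(O[Si](C)(C)C(C)(C)C)c(O[Si](C)(C)C(C)(C)C)c4)cc(=O)c3c2OCOCC[Si](C)(C)C)C(C)(C)CC[C@@H]1O | intermediate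
32 | 2-(3,4-dihydroxyphenyl)-5,7-dihydroxy-6-{[(1S,3S)-3-hydroxy-6,6-dimethyl-2-methylidenecyclohexyl]methyl}-4H-chromen-4-one | C=C1[C@@H](Cc2c(O)cc3oc(-c4ccc(O)c(O)c4)cc(=O)c3c2O)C(C)(C)CC[C@@H]1O | target

**Step count**
Total: 20 steps. Longest linear sequence: 16 steps (5 → 32 through steps 3–16, 19 and 20). Side branches: steps 1–2 (alcohol 4) and steps 17–18 (alkyne 28).

**Steps most likely to fail**

Step 14. The carbene ligand may discriminate the two aldehyde faces too weakly, so that cis and trans silyl ethers form together, and the terminal alkyne may oligomerise if the addition is too fast. The fallback sets out again from 21 and 22 and separates ring closure from stereocontrol. The cyclisation is run under substrate control with Ni(cod)2 and the achiral ligand PBu3; if the chair with the arylmethyl group and the O–Ni bond both equatorial then dominates, the product is the cis (1R,3S) silyl ether F1. Hydrolysis of the triethylsilyl ether (AcOH–THF–H2O) gives the cis alcohol F2. A Mitsunobu reaction with 4-nitrobenzoic acid (PPh3, DIAD) inverts C-f and gives the trans 4-nitrobenzoate F3. Methanolysis (K2CO3, MeOH) gives the trans alcohol F4 with the aryl TIPS ether still in place, and Bu4NF then brings the route back at 24.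

Step 19. Oxidative addition to the electron-rich, doubly ortho-substituted iodide may be slow, so that reductive deiodination, capture of the acylpalladium species by diethylamine or 5-exo closure to the aurone compete with the 6-endo annulation. The fallback sets out from 25 and 28 and makes the alkynone without palladium or carbon monoxide. Alkyne 28 is deprotonated (n-BuLi, −78 °C) and acylated with N-methoxy-N-methylcarbamoyl chloride to give the alkynyl Weinreb amide F5. Iodophenol 25 is deprotonated at both hydroxyls (MeLi, 2 equiv), subjected to iodine–lithium exchange (t-BuLi, 2 equiv, −78 °C) and acylated by F5. Cold aqueous quench gives alkynone 29, where the route is rejoined; Et2NH in EtOH carries 29 through 30 to 31.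

Step 8. Enolisation may leak towards the other ketene acetal geometry, and since each geometry leads to the opposite configuration at C-b this lowers the enantiomeric purity. The fallback sets out from 13 and replaces reliance on kinetic geometry control by separation of diastereomers on a covalently bound auxiliary. The rearrangement is run as before but quenched with dilute acid, which gives the free acid F6. The acid is activated (pivaloyl chloride, Et3N) and coupled with lithiated (S)-4-benzyl-1,3-oxazolidin-2-one to give the N-acyl oxazolidinone F7, from which the C-b epimer is removed by chromatography. Reductive cleavage with LiBH4 returns the route at 16.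

**Further compounds**
F1 | step 14 | triethyl{[(1R,3S)-3-(Ar-methyl)-4,4-dimethyl-2-methylidenecyclohexyl]oxy}silane | C=C1[C@@H](Cc2c(OCOCC[Si](C)(C)C)cc(O[Si](C(C)C)(C(C)C)C(C)C)cc2OCOCC[Si](C)(C)C)C(C)(C)CC[C@H]1O[Si](CC)(CC)CC
F2 | step 14 | (1R,3S)-3-(Ar-methyl)-4,4-dimethyl-2-methylidenecyclohexan-1-ol | C=C1[C@@H](Cc2c(OCOCC[Si](C)(C)C)cc(O[Si](C(C)C)(C(C)C)C(C)C)cc2OCOCC[Si](C)(C)C)C(C)(C)CC[C@H]1O
F3 | step 14 | (1S,3S)-3-(Ar-methyl)-4,4-dimethyl-2-methylidenecyclohexyl 4-nitrobenzoate | C=C1[C@@H](Cc2c(OCOCC[Si](C)(C)C)cc(O[Si](C(C)C)(C(C)C)C(C)C)cc2OCOCC[Si](C)(C)C)C(C)(C)CC[C@@H]1OC(=O)c3ccc(cc3)[N+](=O)[O-]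
F4 | step 14 | (1S,3S)-3-(Ar-methyl)-4,4-dimethyl-2-methylidenecyclohexan-1-ol | C=C1[C@@H](Cc2c(OCOCC[Si](C)(C)C)cc(O[Si](C(C)C)(C(C)C)C(C)C)cc2OCOCC[Si](C)(C)C)C(C)(C)CC[C@@H]1O
F5 | step 19 | N-methoxy-N-methyl-3-[3,4-bis(TBS-oxy)phenyl]prop-2-ynamide | CON(C)C(=O)C#Cc1ccc(O[Si](C)(C)C(C)(C)C)c(O[Si](C)(C)C(C)(C)C)c1
F6 | step 8 | (2S,4E)-2-(Ar-methyl)-6-(TBS-oxy)-3,3-dimethylhex-4-enoic acid | OC(=O)[C@@H](Cc1c(OCOCC[Si](C)(C)C)cc(O[Si](C(C)C)(C(C)C)C(C)C)cc1OCOCC[Si](C)(C)C)C(C)(C)/C=C/CO[Si](C)(C)C(C)(C)C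
F7 | step 8 | (4S)-4-benzyl-3-[(2S,4E)-2-(Ar-methyl)-6-(TBS-oxy)-3,3-dimethylhex-4-enoyl]-1,3-oxazolidin-2-one | O=C1OC[C@H](Cc2ccccc2)N1C(=O)[C@@H](Cc3c(OCOCC[Si](C)(C)C)cc(O[Si](C(C)C)(C(C)C)C(C)C)cc3OCOCC[Si](C)(C)C)C(C)(C)/C=C/CO[Si](C)(C)C(C)(C)C
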